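Late in the grey run target is falling, 40% at 6.00 min and 30% at 10.0 min, although 18% of starting material still stands there to feed it.

| setting | green | grey | flask |
|---|---|---|---|
| starting material | 0.010 M (fed, over 4.0 s) | 0.010 M (fed, over 4.0 s) | 0.010 M (fed, over 4.0 s) |
| partner | 10 mM | 10 mM | 10.0 mM |
| free catalyst | 15 µM | 10 µM | 15 µM |
| remark | the very flask that is asked about, followed so far; the fed solution adds 0.20 times the starting volume | run made earlier; the fed solution adds 0.20 times the starting volume | the fed solution adds 0.20 times the starting volume |
| time |  |  | 10 min |

| run | time / min | target / % | starting material / % |
|---|---|---|---|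
| green | 0.833 | 21 | 79 |
| green | 1.33 | 33 | 66 |
| green | 1.50 | 33 | 65 |
| green | 2.00 | 41 | 51 |
| green | 3.00 | 47 | 39 |
| green | 4.00 | 44 | 33 |
| grey | 0.833 | 17 | 85 |
| grey | 1.33 | 20 | 76 |
| grey | 2.50 | 35 | 61 |
| grey | 4.00 | 39 | 45 |
| grey | 6.00 | 40 | 31 |
| grey | 10.0 | 30 | 18 |

(each reading ± 1.5 percentage points)

- every charge counts on the volume at the start, and the solution that is fed holds the whole dose
- what was read earlier has a scatter of 1.5 percentage points, one standard deviation

* when, up to 10 min, the flask holds most target
* the amount of target, in percent of the starting material charged, at that time
* the first time at which target reaches 13%, in the same percent, in min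

Question: what does one molecule face? Answer: a molecule of starting material has some chance per minute of becoming target, and a molecule of target has some chance per minute of leaving.

Question: when is target highest? Answer: where arrivals equal departures, so c(starting material) times the first chance equals c(target) times the second. At that moment the ratio of the two chances, a selectivity factor, can be read as c(starting material)/c(target). At the highest reading of the green run, which is the flask followed so far, this top ratio is 0.830.

Follow-up: is that reading really the top? Not surely, since 47% at 3.00 min and 44% at 4.00 min differ by 3 percentage points, and each reading has a scatter of 1.5 points. The ratio is therefore a loose reading, and it belongs to the charges of the green run: the grey run has 10 µM of free catalyst against 15 µM, so I don't carry the ratio between those two runs.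

Question: what does it give for the flask, which is the green run followed further? Answer: the green ratio is 1.24 at 2.00 min, above 0.830, and 0.750 at 4.00 min, below it, so target is rising at the first of these times and falling at the second. I put the top near 3.00 min, somewhere between those two times.

The forecast puts the top later than my 3.00 min: 3.5 min (2.9 min to 4.4 min), with 47% (44.5% to 49.5%) and 0.49 min (0.38 min to 0.62 min). Its ground for the time is that “the data peak earlier, 47 at 3 and 44 at 4”.

The flask gives 3.53 min, 44.9% and 0.459 min, each inside the forecast's range, though the best stands 0.40 points above the low end. Target stands at 43.9% at 2.83 min and at 43.9% at 4.42 min. The top ratio times the best gives c(starting material) at the top as 37.3%, and the flask holds 36.2% at 3.53 min.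

    catalyst intermediate D → free catalyst + target (k = 36.0 s⁻¹)
    starting material + free catalyst ⇌ catalyst intermediate A (K = 110 M⁻¹, k = 4600 M⁻¹ s⁻¹)
    catalyst intermediate A ⇌ catalyst intermediate B (K = 0.840, k = 45.0 s⁻¹)
    target + by-product → side product (k = 0.890 M⁻¹ s⁻¹)
    catalyst intermediate C ⇌ by-product + catalyst intermediate D (K = 0.00590 M, k = 710 s⁻¹)
    partner + catalyst intermediate B → catalyst intermediate C (k = 2400 M⁻¹ s⁻¹)

Now the same flask read at 2.5 min. A straight line between the green ratios 1.24 at 2.00 min and 0.830 at 3.00 min gives 1.04 at that time, above the top ratio, so target should still be rising and the highest amount so far should be the amount then. The computed flask has 42.7% as its highest amount and 42.7% at the reading.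

(The runs are calculated from invented constants; noise was put on by code.)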